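**Retrosynthetic overview**
- Open the pyranone (ring C) of prosogerin C at the aryl C8a–O1 bond. The enol oxygen of a 1,3-diaryl-1,3-diketone takes the place of an ortho-methoxy group on ring A, with loss of MeOH.
- Cut the 1,3-diketone by a crossed Claisen disconnection into an aryl methyl ketone (ring A) and a methyl benzoate (ring B).
- Rings A and B are bought with all five retained methoxy groups in place. Ring C is the only ring formed, and it is formed last.

Assumption: prosogerin C is a planar flavone with no stereocentre or stable axis, so there is no enantiomer to control. The only stereocentre that appears (C8a of transient 5) is erased in the same step.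

**Step 1**
Reactants: 1 2',4',5'-trimethoxyacetophenone; 2 methyl 3,4,5-trimethoxybenzoate (1.2 equiv)
Product: 4 1-(2,4,5-trimethoxyphenyl)-3-(3,4,5-trimethoxyphenyl)propane-1,3-dione, via sodium diketonate 3 (not isolated)
Conditions: NaH (2.5 equiv), THF, reflux, 4 h; then 1 M aq HCl, 0 °C
Reagents that add atoms: none
Why: Crossed Claisen condensation, in which only 1 can enolise, 2 is a non-enolisable ester, and irreversible deprotonation to the stabilised diketonate 3 drives the equilibrium, as in industrial dibenzoylmethane syntheses; no stereocentre is formed.

**Step 2**
Reactants: 4 1-(2,4,5-trimethoxyphenyl)-3-(3,4,5-trimethoxyphenyl)propane-1,3-dione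
Product: 6 prosogerin C (6,7,3',4',5'-pentamethoxyflavone), via ipso ketal radical 5 (not isolated)
Conditions: 9-mesityl-3,6-di-tert-butyl-10-phenylacridinium tetrafluoroborate (5 mol %), 455 nm LEDs, DCE/HFIP 4:1 (0.05 M), degassed, N2, 30 °C, 24 h
Reagents that add atoms: none
Why: Proposed new method: an intramolecular cation-radical-accelerated nucleophilic aromatic substitution in which an enol oxygen displaces an aryl methoxy group and closes a 4-pyranone. The excited acridinium (about +2.1 V vs SCE) oxidises ring A of 4 by one electron; ring A is estimated at about +1.4 V and is the most easily oxidised π-system, against about +1.7 V for ring B. In that radical cation the positive charge sits mainly on the para-related methoxy-bearing carbons C2 and C5. The enol oxygen on the ring B side can reach only C2, through a six-membered transition state, and loss of the enol proton gives ketal radical 5. HFIP-assisted loss of methoxide then gives the flavone radical cation, which takes an electron back from the acridine radical or from fresh 4 (chain), so the step is redox-neutral and releases only MeOH. Because there is no terminal oxidant, attack at any C–H position (C6 of ring A, C2' of ring B) is reversible and unproductive, and exchange with the freed MeOH is degenerate, so a single flavone regioisomer is expected. The closest known reaction types are acridinium-photoredox substitution of methoxyarenes by intermolecular azole, amine and cyanide nucleophiles, and base-mediated O-arylation of 1-(2-haloaryl)-1,3-diketones to chromones; the latter polar pathway is shut down here by the electron-rich ring A, which is exactly what makes the oxidative pathway easy.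

**Compound list**
1 | 2',4',5'-trimethoxyacetophenone | CC(=O)c1cc(OC)c(OC)cc1OC | starting material
2 | methyl 3,4,5-trimethoxybenzoate | COC(=O)c1cc(OC)c(OC)c(OC)c1 | starting material
3 | sodium 1-(2,4,5-trimethoxyphenyl)-3-(3,4,5-trimethoxyphenyl)propane-1,3-dion-2-ide (sodium diketonate, drawn as the carbon-centred resonance form) | [Na+].COc1cc(OC)c(cc1OC)C(=O)[CH-]C(=O)c1cc(OC)c(OC)c(OC)c1 | intermediate
4 | 1-(2,4,5-trimethoxyphenyl)-3-(3,4,5-trimethoxyphenyl)propane-1,3-dione (drawn as the diketo form; mainly the chelated enol in solution) | COc1cc(OC)c(cc1OC)C(=O)CC(=O)c1cc(OC)c(OC)c(OC)c1 | intermediate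
5 | ipso ketal radical: 6,7,8a-trimethoxy-4-oxo-2-(3,4,5-trimethoxyphenyl)-8aH-chromen-4a-yl radical (racemic, transient; one resonance form drawn) | COC1=CC2(OC)OC(=CC(=O)[C]2C=C1OC)c1cc(OC)c(OC)c(OC)c1 | intermediate
6 | prosogerin C, 6,7-dimethoxy-2-(3,4,5-trimethoxyphenyl)-4H-chromen-4-one | COc1cc2oc(-c3cc(OC)c(OC)c(OC)c3)cc(=O)c2cc1OC | target

**Totals**
Total step count: 2. Longest linear sequence: 2.

**Steps most likely to fail**
The route has only two steps, so both are ranked.

Most at risk is step 2, the proposed new ring closure.
- The neutral, internally hydrogen-bonded enol may be too weak a nucleophile.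
- Back electron transfer may outrun ipso attack.
- The enol π-system may be oxidised instead of ring A.
- Traces of O2 could turn the reversible C6–H adduct into the 5,7,8-trimethoxy isomer.

The fallback uses known chemistry and forms the other pyranone C–O bond (O1–C2) instead. It sets out from 4 and comes back at 6. Chelation-controlled cleavage of the methoxy group ortho to the carbonyl with BCl3 (3 equiv, CH2Cl2, −78 to 0 °C, aqueous work-up) gives 1-(2-hydroxy-4,5-dimethoxyphenyl)-3-(3,4,5-trimethoxyphenyl)propane-1,3-dione F1. Acid cyclodehydration of this compound (catalytic H2SO4, AcOH, 100 °C), the closing stage of the Baker–Venkataraman flavone synthesis, delivers 6. Low temperature and short contact time protect the central methoxy group of ring B.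

Second is step 1. The electron-rich, ortho-substituted ketone enolate may acylate slowly, which would allow self-condensation of 1 or incomplete conversion.

The fallback replaces acylation by an aldol addition and oxidation. It sets out from 1 and comes back at 4. Kinetic enolisation of 1 with LiN(iPr)2 (THF, −78 °C) and addition to commercial 3,4,5-trimethoxybenzaldehyde gives racemic 3-hydroxy-1-(2,4,5-trimethoxyphenyl)-3-(3,4,5-trimethoxyphenyl)propan-1-one F2. Oxidation with 2-iodoxybenzoic acid (EtOAc, reflux), a standard route from β-hydroxy ketones to 1,3-diketones, gives 4 and removes the stereocentre.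

**Further compounds**
F1 | step 2 | 1-(2-hydroxy-4,5-dimethoxyphenyl)-3-(3,4,5-trimethoxyphenyl)propane-1,3-dione | COc1cc(O)c(cc1OC)C(=O)CC(=O)c1cc(OC)c(OC)c(OC)c1
F2 | step 1 | 3-hydroxy-1-(2,4,5-trimethoxyphenyl)-3-(3,4,5-trimethoxyphenyl)propan-1-one (racemic) | COc1cc(OC)c(cc1OC)C(=O)CC(O)c1cc(OC)c(OC)c(OC)c1
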